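In a one-step world, starting material and reagent meet in a single equilibrium, and I reckoned these flasks as if they lived there.

| setting | beta | zeta | epsilon | flask |
|---|---|---|---|---|
| starting material | 0.10 M | 0.10 M | 0.050 M | 0.10 M |
| reagent in the second phase | 0.060 M | 0.24 M | 0.12 M | 0.120 M |
| remark | run made earlier | run made earlier | run made earlier |  |
| time |  |  |  | 40 min |
| volume of the second phase over the first |  |  |  | 2.0 |

- beta (time / min: starting material / %, product / %): 2.00: 97.4, 3.3; 4.00: 96.9, 2.9; 6.00: 96.6, 2.5; 12.0: 97.3, 3.0; 25.0: 96.6, 2.7
- zeta (time / min: starting material / %, product / %): 2.00: 89.2, 9.4; 6.00: 90.2, 10.2; 12.0: 90.5, 10.3; 15.0: 89.9, 10.7; 25.0: 89.9, 9.8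
- epsilon (time / min: starting material / %, product / %): 2.00: 95.2, 3.9; 4.00: 94.4, 5.5; 6.00: 94.7, 5.1; 12.0: 94.8, 4.7; 25.0: 94.9, 5.6

(each reading ± 0.5 percentage points)

- why nothing more happens at 40 min, or that something still does (forward and back rates have come level / all of the starting material has reacted / it is still moving)
- how much of the starting material has reacted by 40 min
- how much product there is at 40 min, in percent of the starting material charged

- in the second phase: reagent in the second phase; everything else is in the first
- charges count per volume of the first phase; a concentration in a rate is the amount of a species over the volume of its own phase; every rate counts per litre of the first phase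
- the earlier runs hold the two phases in the same ratio of volumes as the flask asked about
- the reaction counts as stopped when no species that holds the starting material changes by six tenths of a point or more over the second half of the time

In the zeta run, product went from 9.4% at 2.00 min to 9.8% at 25.0 min, no trend against a scatter of 0.5 percentage points. Starting material stood at 89.9% at the end, so I read a balance, not an exhaustion, and one reached well before 40 min. Mean product in the beta, zeta and epsilon runs was 2.88%, 10.1% and 4.96%.

I carried one number, the apparent equilibrium constant K′ = [product]/([starting material]·([reagent charged] − [product])), everything counted per litre of the first phase. The runs gave 0.519 L mol⁻¹, 0.488 L mol⁻¹ and 0.444 L mol⁻¹, with a mean of 0.484 L mol⁻¹. The phase ratio stayed the same, and the flask's reagent charge lay inside the runs.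

My bench rule took the even split, where [product] = [starting material], as the zero, and set the odds of product equal to K′ times the reagent charge, whatever the starting material charge. For the flask that gave 5.48%. The rule treats the reagent as untouched, but product holds a share of it, namely the yield times the ratio of charges, 0.833. I took the rule to hold while that share of the reagent charge stays small; for the flask it was 4.56%, so I put the flask inside that border. With the balance written in full, I reached 5.26%.

The forecast said forward and back rates have come level, with 5.2% reacted and 5.2% product, and reasoned: “The phase ratio is the same in the flask, so K′ carries over unchanged.” My figure stood 0.060 points above it.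

In the flask, forward and back rates have come level, with 5.14% reacted and 5.14% product at 40 min.

    reagent in the reaction phase ⇌ reagent in the second phase, rate k1*([reagent in the reaction phase] - [reagent in the second phase]/K1) per volume of the first phase (partition coefficient = 3.10, kL = 2.70 s⁻¹)
    starting material + reagent in the reaction phase ⇌ product (K = 4.20 L mol⁻¹, k = 7.50 L mol⁻¹ s⁻¹)
    reagent in the reaction phase ⇌ dormant form (K = 1.70, k = 0.160 s⁻¹)

The neighbour flask, the same but charged with 0.40 M of starting material, has a ratio of charges of 3.33 against 0.833. The bench rule, blind to that charge, still said 5.48%. K′ at 0.484 L mol⁻¹ with the full balance, which had given 5.26% for the flask, gave 4.67% here. Product in the neighbour held 15.3% of the reagent charge, against 4.28% in the flask. The neighbour ended at 4.58% product, with 95.4% of its starting material still there.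

Readings and results stem from a simulated flask on assumed constants, noise included.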